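The numbers in the tables come from a simulation with made-up constants; the scatter is artificial.

In the south-east run 37.4 % of the electrophile is left at 3.00 min, yet product stands at just 11.1 %.

| setting | north-east | south-east | alder | larch | birch |
|---|---|---|---|---|---|
| electrophile | 0.25 M | 0.12 M | 0.25 M | 0.25 M | 0.25 M |
| free base | 0.275 M | 0.275 M | 0.280 M | 0.360 M | 0.460 M |
| protonated nucleophile | 0.20 M | 0.30 M | 0.300 M | 0.300 M | 0.300 M |
| remark | run made earlier | run made earlier |  |  |  |
| time |  |  | 8.0 min | 8.0 min | 8.0 min |

- north-east (time / min: electrophile / %, product / %): 0.250: 90.0, 2.0; 0.667: 76.7, 2.8; 1.33: 62.0, 5.1; 2.00: 50.6, 5.9; 3.00: 40.5, 8.1
- south-east (time / min: electrophile / %, product / %): 0.500: 81.0, 3.3; 1.00: 68.2, 5.1; 1.50: 56.8, 5.7; 2.50: 42.5, 9.8; 3.00: 37.4, 11.1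

(scatter of a reading: 0.5 percentage points)

- part of the electrophile that has reacted at the end, alder
- part of the electrophile that has reacted at the end, larch
- part of the electrophile that has reacted at the end, birch
- what raising the concentration of free base from its lowest to its highest value here does to the part of the electrophile that has reacted (changes below 5 percentage points count as none) (it falls / it rises / no change)

- what has gone from electrophile into another species counts as reacted, even if it can come back
- no earlier run changes the charge of free base; that part of a forecast is a guess

Take the main step first, electrophile to product. With that step by itself the two columns would sum to the charge, and they do not. At 3.00 min the missing part is 51.5 % in the south-east run and 51.4 % in the north-east run, nearly equal, although c(electrophile) is 0.12 M in the first and 0.25 M in the second. The two runs also differ in protonated nucleophile, 0.30 M against 0.20 M, but a loss with the same percentage at both charges looks first order in electrophile.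

So add a second process, taken here as a reversible exchange of the electrophile with a hidden species, its resting state. Electrophile and hidden species together are whatever is not yet product. The part of this sum that is still electrophile, once the exchange has relaxed, is the free share, read from the scattered south-east readings as about 26.8 %. It starts at the whole, and the south-east run reads 60.2 % at 1.50 min and 42.1 % at 3.00 min. Three equally spaced points of an exponential give that end value and a half-life of 1.33 min, short against 8.0 min. The share can therefore be frozen at its end value.

Last comes the drain to product. The north-east run, with 0.20 M of protonated nucleophile against 0.300 M in the three new flasks, gives about 0.0384 /min on free electrophile, which carries its product to an estimated 13.2 % at 8.0 min. The reacted part is then one minus the free share times what is not product, about 76.8 %. Each further point of product adds 26.8 % of a point. Free base was not varied in the earlier runs, so its effect is a guess, but on this reckoning it acts through product, and the reckoning puts alder, larch and birch all near 76.8 %, with no change.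

The forecast for the three flasks is 79 %, 88 % and 95 %; of the trend it says it rises, with the remark “Base order is inferred, never tested directly.”

Alder, larch and birch give 77.3 %, 78.0 % and 78.7 %, so the answer on the trend is no change, with 1.4 percentage points between the lowest and the highest free base.

    electrophile + nucleophile ⇌ acid set free + product (K = 1.60, k = 0.0180 /M/s)
    nucleophile + acid set free ⇌ protonated nucleophile, settled at all times (K = 5100 /M)
    acid set free + free base ⇌ salt of the base, settled at all times (K = 360 /M)
    electrophile ⇌ dormant form (K = 2.80, k = 0.00580 /s)

The missing part is the dormant form, 61.6 % in larch at 8.00 min. In larch, product at 8.00 min is 16.4 %, and the free share turns this into 77.6 % reacted, against 78.0 %. A further flask like larch holds 1.2 M of protonated nucleophile. Its product at 8.00 min is 27.5 %, so the same reckoning gives 80.6 % reacted. That flask gives 81.9 %, with 18.1 % of the electrophile left.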